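## Analysis of the target

4-O-Demethylplanaic acid is a depside: two benzene rings, each a 5-pentylresorcinol carrying one extra carbon, joined by an aryl ester. Ring A is a benzoic acid with the free carboxyl at C1, a methoxy at C2, the ester oxygen at C4 and a pentyl at C6. Ring B is the acyl part, with the ester carbonyl at C1, a methoxy at C2, a free hydroxyl at C4 and a pentyl at C6. There is no stereocentre, so every problem is one of regiochemistry and chemoselectivity: three phenolic oxygens and two carboxyl carbons must each end up in a different state. The sensitive groups are the depside ester (open to hydrolysis and transesterification, although shielded by the two ortho groups of ring B), the free phenol, and the electron-rich 2,6-disubstituted benzoic acid of ring A, which can lose carbon dioxide under acid and heat. Both carbonyl carbons sit between two ortho substituents, so acyl transfer at either is slow. A conventional plan must also carry the ring A acid through the depside coupling under a protecting group of its own. The strategy rests on the fact that the only free carboxyl stands on ring A C1, between the C2 methoxy and the C6 pentyl and para to the C4 ester oxygen. That is the position at which olivetol is brominated, so C1 can travel as a bromide through the depside coupling and be turned into the acid at the end.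

## Retrosynthetic reasoning

Target 22 is traced back to its ring B benzyl ether 21 by cutting the benzylic O–CH2 bond. The ring B phenol has to be masked while ring B is activated as an acyl donor and while the metal-mediated step runs. A benzyl group is removed under neutral conditions that leave the aryl ester, the methyl ethers and the free acid alone. The forward step only has to cleave one benzylic C–O bond.

Acid 21 is cut at the bond between ring A C1 and the carboxyl carbon, giving aryl bromide 19 and carbon dioxide 20. This is the only C–C bond whose cleavage removes the free acid from the molecule. With it gone, ring A needs no ester protecting group, and the hindered acid, which is prone to decarboxylation, is not carried through earlier steps. The forward reaction has to carboxylate a bromide flanked by a methoxy and a pentyl group without touching the aryl ester two rings away.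

Bromide 19 is cut at the acyl C–O bond of the depside into phenol 8 and acid chloride 18, which is made from acid 17. The hydroxyl of 8 has two hydrogen neighbours and is a good nucleophile, so the hindrance lies only on the acyl side and is answered by the most reactive acyl derivative. Cutting the aryl–oxygen bond instead would need a C–O cross-coupling for a bond that ordinary acylation forms.

Phenol 8 is taken back through silyl ether 7 and monosilyl bromoresorcinol 5 to bromoresorcinol 3, and this to olivetol 1 and N-bromosuccinimide 2. In 1 the two ring positions between a hydroxyl and the pentyl group are equivalent, so bromination needs no control beyond stopping at one bromine. Once in place, the bromine makes the two hydroxyls different: silyl chloride 4 should take the open one, iodomethane 6 then caps the one beside bromine, and desilylation frees the phenol for the coupling.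

Acid 17 is taken back through aldehydes 15 and 14 to the dihydroxy aldehyde 12, and this to olivetol 1, with dimethylformamide 9 as the source of the formyl carbon and water 10 as the source of its oxygen. The formyl group enters at the same nuclear position as the bromine of ring A. Its hydrogen bond to the neighbouring hydroxyl then sets the order of etherification: benzyl bromide 13 takes the free C4 hydroxyl, iodomethane 6 the chelated C2 hydroxyl, and sodium chlorite 16 raises the aldehyde to the acid. Both rings therefore come from 1.

## Alternatives that were turned down

Alternative 1: Ring B is disconnected at its C1–C6 bond and, in effect, unfolded into a linear polyketide chain. The aryl triketo ester A2 (the 3,5,7-trioxododecanoate of the ring A phenol, with the ring A acid as benzyl ester) would be treated with a mild tertiary amine. C2 of the chain would add to the C7 ketone, and dehydration and enolisation would give the depside A1 with a 2,4-dihydroxy-6-pentylbenzoyl ring B.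
- For: ring B and its whole substitution pattern arise in one step. The depside ester is made while the acyl carbon is still unhindered, so the slow acylation of the chosen route (step 9) is avoided. On this point the alternative is stronger.
- Against: A2 is an aryl ester of a poly-β-keto acid, and an aryloxide is a good leaving group. Attack of the C5 enol oxygen on the ester carbonyl would give pyrone A3 and expel ring A, and a Claisen closure from C6 onto C1 would do the same. Both compete with the wanted aldol.
- Against: A1 has both ring B hydroxyls free, whereas the target needs the chelated C2 oxygen methylated and the C4 oxygen free. Protection at C4, a forced methylation next to a base-sensitive aryl ester, and deprotection must follow, which uses up the step economy.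
- Comparison: the chosen route sets the ring B pattern at the aldehyde stage, where chelation helps. It offers a precursor made only by robust aromatic chemistry in place of a fragile open-chain one.

Alternative 2: Ring A is disconnected at C3–C4 and C5–C6. Pyrone A5 (benzyl 4-methoxy-2-oxo-6-pentyl-2H-pyran-5-carboxylate) and ketene acetal A6 (1,1-bis(trimethylsilyloxy)ethene) would combine in an inverse-demand [4+2] cycloaddition. Decarboxylative cycloreversion, loss of a silanol and desilylation would give phenol A4 (benzyl 4-hydroxy-2-methoxy-6-pentylbenzoate).
- For: the methoxy at C2 and the hydroxyl at C4 are placed by construction, so no two phenols have to be told apart. Here the alternative is stronger than the chosen route, which relies on a steric preference in step 2.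
- Against: the 4-methoxy group of A5 donates into the diene and lowers its electron demand. The terminus that must bond to the nucleophilic carbon of A6 is the fully substituted C6 bearing the pentyl chain. A5 itself needs several steps.
- Against: the step delivers only a simple tetrasubstituted benzene that aromatic substitution on 1 reaches in a few steps. Acylation with 18 and a double hydrogenolysis would still follow.
- Comparison: the chosen route builds no ring and spends its single uncertain step on the one C–C bond that removes the ring A ester protecting group. The alternative still carries that group, although it falls in the final hydrogenolysis at no cost in steps.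

Alternative 3: The depside is disconnected at the bond between the ester oxygen and ring A C4. The ring B acid (compound 17 of the route below) and boronic acid A8 ([4-(benzyloxycarbonyl)-3-methoxy-5-pentylphenyl]boronic acid) would be joined by a divalent copper salt and a base in air, by a Chan–Lam coupling through a trivalent copper aryl carboxylate, to give the dibenzyl-protected depside A7.
- For: the carboxylate reacts through oxygen, so the two ortho groups around the carbonyl carbon of ring B, which slow step 9, do not matter. The coupling is convergent and runs at room temperature. On the coupling itself the alternative is stronger.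
- Against: A8 needs extra steps and is most easily derived from the very phenol that could be acylated directly. Copper-mediated arylation of carboxylates is less dependable than that of amines and phenols, a hindered carboxylate binds copper poorly, and protodeboronation, oxidation of the boronic acid and homocoupling compete.
- Against: the ring A acid must be carried as a benzyl ester.
- Comparison: the chosen route forms the depside bond by plain acylation of a cheap phenol, and its transition-metal step installs a carbon atom instead of re-forming a C–O bond. It has fewer steps in total.

Key step: step 10

Assumption: ring A is the benzoic acid ring and ring B the acyl ring, numbered as in the analysis; monobromination and formylation of olivetol are taken to occur at C4, the usual site of attack on 5-alkylresorcinols.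

## Route

Step 1
Reactants: 1 olivetol (5-pentylbenzene-1,3-diol); 2 N-bromosuccinimide
Product: 3 4-bromo-5-pentylbenzene-1,3-diol
Conditions: NBS (1.0 equiv, slow addition), THF, −78 °C → 0 °C
Reagents that add atoms: N-bromosuccinimide, O=C1CCC(=O)N1Br
Why: Electrophilic aromatic bromination; the two equivalent positions between a hydroxyl and the pentyl group are para to one hydroxyl and ortho to the other and should react faster than C2 between the two hydroxyls. One equivalent at low temperature should limit the second bromination.

Step 2
Reactants: 3 4-bromo-5-pentylbenzene-1,3-diol; 4 triisopropylsilyl chloride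
Product: 5 2-bromo-3-pentyl-5-[(triisopropylsilyl)oxy]phenol
Conditions: TIPSCl (1.05 equiv), imidazole, CH2Cl2, 0 °C
Reagents that add atoms: triisopropylsilyl chloride, CC(C)[Si](Cl)(C(C)C)C(C)C
Why: Silylation of a phenol through the N-silylimidazolium ion; the bulky silyl group should choose the hydroxyl para to bromine, which has two hydrogen neighbours, over the hydroxyl beside bromine, which is shielded and weakly hydrogen-bonded to the halogen.

Step 3
Reactants: 5 2-bromo-3-pentyl-5-[(triisopropylsilyl)oxy]phenol; 6 iodomethane
Product: 7 (4-bromo-3-methoxy-5-pentylphenoxy)triisopropylsilane
Conditions: MeI, K2CO3, acetone, reflux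
Reagents that add atoms: iodomethane, CI
Why: Williamson ether synthesis on the remaining phenol; the aryl triisopropylsilyl ether should withstand carbonate in dry acetone.

Step 4
Reactants: 7 (4-bromo-3-methoxy-5-pentylphenoxy)triisopropylsilane
Product: 8 4-bromo-3-methoxy-5-pentylphenol
Conditions: TBAF, AcOH, THF, 0 °C → rt
Reagents that add atoms: none
Why: Fluoride-induced desilylation driven by the Si–F bond; the buffered conditions leave the aryl bromide and the methyl ether untouched.

Step 5
Reactants: 1 olivetol; 9 N,N-dimethylformamide; 10 water
Product: 12 2,4-dihydroxy-6-pentylbenzaldehyde, via iminium chloride 11 (not isolated)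
Conditions: POCl3, DMF, 0 °C → rt; then H2O, 50 °C
Reagents that add atoms: N,N-dimethylformamide, CN(C)C=O; water, O
Why: Vilsmeier–Haack formylation; the chloroiminium ion attacks the position para to one hydroxyl and ortho to the other, and hydrolysis of iminium salt 11 gives the aldehyde, which is stabilised by a hydrogen bond from the C2 hydroxyl.

Step 6
Reactants: 12 2,4-dihydroxy-6-pentylbenzaldehyde; 13 benzyl bromide
Product: 14 4-(benzyloxy)-2-hydroxy-6-pentylbenzaldehyde
Conditions: BnBr (1.05 equiv), K2CO3 (1.1 equiv), acetone, rt → 40 °C
Reagents that add atoms: benzyl bromide, BrCc1ccccc1
Why: Williamson ether synthesis; the C4 hydroxyl is the more acidic and the unhindered one, while the C2 hydroxyl is held in a hydrogen bond to the aldehyde and should not be alkylated with one equivalent of weak base.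

Step 7
Reactants: 14 4-(benzyloxy)-2-hydroxy-6-pentylbenzaldehyde; 6 iodomethane
Product: 15 4-(benzyloxy)-2-methoxy-6-pentylbenzaldehyde
Conditions: MeI, K2CO3, DMF, 50 °C
Reagents that add atoms: iodomethane, CI
Why: Williamson ether synthesis under more forcing conditions; a polar aprotic solvent and excess iodomethane overcome the chelation of the only remaining hydroxyl.

Step 8
Reactants: 15 4-(benzyloxy)-2-methoxy-6-pentylbenzaldehyde; 16 sodium chlorite
Product: 17 4-(benzyloxy)-2-methoxy-6-pentylbenzoic acid
Conditions: NaClO2, NaH2PO4, 2-methyl-2-butene, t-BuOH/H2O, rt
Reagents that add atoms: sodium chlorite, [Na+].[O-]Cl=O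
Why: Pinnick oxidation; chlorous acid adds to the aldehyde and fragments to the acid, and the alkene traps the hypochlorous acid that would otherwise chlorinate the electron-rich ring.

Step 9
Reactants: 17 4-(benzyloxy)-2-methoxy-6-pentylbenzoic acid; 8 4-bromo-3-methoxy-5-pentylphenol
Product: 19 4-bromo-3-methoxy-5-pentylphenyl 4-(benzyloxy)-2-methoxy-6-pentylbenzoate, via acid chloride 18 (not isolated)
Conditions: (COCl)2, cat. DMF, CH2Cl2, 0 °C → rt; evaporate; then 8, Et3N, DMAP, CH2Cl2, rt → reflux
Reagents that add atoms: none
Why: Acid chloride formation followed by DMAP-catalysed acylation of a phenol; the electron-rich aroyl chloride 18 reacts through its acylpyridinium or aroylium ion, which offsets the two ortho groups. The hydroxyl of 8 has no ortho substituent.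

Step 10
Reactants: 19 4-bromo-3-methoxy-5-pentylphenyl 4-(benzyloxy)-2-methoxy-6-pentylbenzoate; 20 carbon dioxide
Product: 21 4-{[4-(benzyloxy)-2-methoxy-6-pentylbenzoyl]oxy}-2-methoxy-6-pentylbenzoic acid
Conditions: NiCl2(PPh3)2 (10 mol%), PPh3 (20 mol%), Et4NI (20 mol%), Mn powder (3 equiv), CO2 (1 atm), 1,3-dimethylimidazolidin-2-one (DMI), rt → 40 °C; then 1 M HCl, 0 °C
Reagents that add atoms: carbon dioxide, O=C=O
Why: Zerovalent nickel, formed from NiCl2(PPh3)2 and Mn, inserts into the C1–Br bond of ring A to give a divalent arylnickel bromide, and Mn, helped by iodide from Et4NI, reduces this to a monovalent arylnickel species that is nucleophilic enough to add to CO2 and form the bond between C1 and the carboxyl carbon. A further one-electron reduction releases the manganese carboxylate and returns zerovalent nickel, and cold dilute acid then frees acid 21. The closest known reaction type is the nickel-catalysed reductive carboxylation of aryl halides with CO2 and Mn at atmospheric pressure and room temperature. No ring is closed and no stereocentre is formed. The step needs chemoselectivity for the C–Br bond over both C–O bonds of the aryl ester and over the benzyl ether. This should hold because oxidative addition of a zerovalent nickel phosphine complex to an aryl bromide is fast at room temperature, whereas ester C–O activation needs heat and strongly donating ligands, and because the ester carbonyl is shielded by the C2 methoxy and C6 pentyl groups of ring B. The two ortho groups on ring A slow the oxidative addition, but they also disfavour the usual side reaction, the union of two aryl groups at nickel to a biaryl, so capture of CO2 should prevail. The acid is formed directly, so ring A carries no ester protecting group at any stage.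

Step 11
Reactants: 21 4-{[4-(benzyloxy)-2-methoxy-6-pentylbenzoyl]oxy}-2-methoxy-6-pentylbenzoic acid
Product: 22 4-O-demethylplanaic acid (4-[(4-hydroxy-2-methoxy-6-pentylbenzoyl)oxy]-2-methoxy-6-pentylbenzoic acid)
Conditions: H2 (1 atm), 10% Pd/C, EtOAc, rt
Reagents that add atoms: none
Why: Hydrogenolysis of a benzyl aryl ether; the aryl ester, the methyl ethers and the carboxylic acid are inert under these neutral conditions, and the mild temperature avoids decarboxylation.

## Compound list

1 | olivetol (5-pentylbenzene-1,3-diol) | CCCCCc1cc(O)cc(O)c1 | starting material
2 | N-bromosuccinimide | O=C1CCC(=O)N1Br | starting material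
3 | 4-bromo-5-pentylbenzene-1,3-diol | CCCCCc1cc(O)cc(O)c1Br | intermediate
4 | triisopropylsilyl chloride | CC(C)[Si](Cl)(C(C)C)C(C)C | starting material
5 | 2-bromo-3-pentyl-5-[(triisopropylsilyl)oxy]phenol | CCCCCc1cc(O[Si](C(C)C)(C(C)C)C(C)C)cc(O)c1Br | intermediate
6 | iodomethane | CI | starting material
7 | (4-bromo-3-methoxy-5-pentylphenoxy)triisopropylsilane | CCCCCc1cc(O[Si](C(C)C)(C(C)C)C(C)C)cc(OC)c1Br | intermediate
8 | 4-bromo-3-methoxy-5-pentylphenol | CCCCCc1cc(O)cc(OC)c1Br | intermediate
9 | N,N-dimethylformamide | CN(C)C=O | starting material
10 | water | O | starting material
11 | [(2,4-dihydroxy-6-pentylphenyl)methylidene]dimethylammonium chloride | CCCCCc1cc(O)cc(O)c1C=[N+](C)C.[Cl-] | intermediate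
12 | 2,4-dihydroxy-6-pentylbenzaldehyde | CCCCCc1cc(O)cc(O)c1C=O | intermediate
13 | benzyl bromide | BrCc1ccccc1 | starting material
14 | 4-(benzyloxy)-2-hydroxy-6-pentylbenzaldehyde | CCCCCc1cc(OCc2ccccc2)cc(O)c1C=O | intermediate
15 | 4-(benzyloxy)-2-methoxy-6-pentylbenzaldehyde | CCCCCc1cc(OCc2ccccc2)cc(OC)c1C=O | intermediate
16 | sodium chlorite | [Na+].[O-]Cl=O | starting material
17 | 4-(benzyloxy)-2-methoxy-6-pentylbenzoic acid | CCCCCc1cc(OCc2ccccc2)cc(OC)c1C(=O)O | intermediate
18 | 4-(benzyloxy)-2-methoxy-6-pentylbenzoyl chloride | CCCCCc1cc(OCc2ccccc2)cc(OC)c1C(=O)Cl | intermediate
19 | 4-bromo-3-methoxy-5-pentylphenyl 4-(benzyloxy)-2-methoxy-6-pentylbenzoate | CCCCCc1cc(OC(=O)c2c(CCCCC)cc(OCc3ccccc3)cc2OC)cc(OC)c1Br | intermediate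
20 | carbon dioxide | O=C=O | starting material
21 | 4-{[4-(benzyloxy)-2-methoxy-6-pentylbenzoyl]oxy}-2-methoxy-6-pentylbenzoic acid | CCCCCc1cc(OC(=O)c2c(CCCCC)cc(OCc3ccccc3)cc2OC)cc(OC)c1C(=O)O | intermediate
22 | 4-O-demethylplanaic acid | CCCCCc1cc(OC(=O)c2c(CCCCC)cc(O)cc2OC)cc(OC)c1C(=O)O | target

## Step count and risks

Total: 11 steps. Longest linear sequence: 7 steps from olivetol 1 (steps 5, 6, 7, 8, 9, 10, 11; the ring A branch through steps 1 to 4 is equally long).

Step 10 (key step). The most likely failure is slow oxidative addition at the electron-rich C–Br bond between two ortho groups. Once the arylnickel species has formed, protonation by traces of water may also outrun insertion of CO2, which would reduce the C–Br bond to C–H. Fallback: from 19, bromine–lithium exchange with t-BuLi (2 equiv) in THF/Et2O at −100 °C would give {4-[4-(benzyloxy)-2-methoxy-6-pentylbenzoyloxy]-2-methoxy-6-pentylphenyl}lithium F1. It is quenched at once with dry CO2 and acidified, and the route is rejoined at 21. The exchange is much faster than addition to an ester whose carbonyl is shielded on both sides, but the temperature must stay low.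

Step 2. Site discrimination between the two phenolic hydroxyls may be poor, with silylation next to bromine or at both oxygens, because the more hindered hydroxyl is also the more acidic. Fallback: the oxygens are differentiated before bromination. From 1, exhaustive methylation (MeI, K2CO3, DMF) would give 1,3-dimethoxy-5-pentylbenzene F2. Cleavage of one methyl ether with NaSEt in DMF at 120 °C, which stops after the first cleavage because the resulting phenoxide resists a second one, would give 3-methoxy-5-pentylphenol F3. Bromination with 2 in MeCN at low temperature, directed para to the free hydroxyl as the stronger donor, rejoins the route at 8.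

Step 9. Acyl transfer at the carbonyl between two ortho groups may be slow, which gives the acid chloride time to lose its benzyl or ortho methyl ether under the hydrogen chloride present. Fallback: from 17, trifluoroacetic anhydride in toluene at rt would form 4-(benzyloxy)-2-methoxy-6-pentylbenzoic trifluoroacetic anhydride F4. It ionises to the aroylium ion and acylates 8 without base, rejoining the route at 19.

Step 3. Carbonate may cause loss or intermolecular transfer of the silyl group, followed by methylation of both oxygens. Fallback: from 5, a Mitsunobu methylation (MeOH, PPh3, diisopropyl azodicarboxylate, THF, 0 °C → rt) forms the methyl ether under near-neutral conditions and gives 7 directly, with no new intermediate.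

## Further compounds

F1 | step 10 | {4-[4-(benzyloxy)-2-methoxy-6-pentylbenzoyloxy]-2-methoxy-6-pentylphenyl}lithium | [Li]c1c(OC)cc(OC(=O)c2c(CCCCC)cc(OCc3ccccc3)cc2OC)cc1CCCCC
F2 | step 2 | 1,3-dimethoxy-5-pentylbenzene | CCCCCc1cc(OC)cc(OC)c1
F3 | step 2 | 3-methoxy-5-pentylphenol | CCCCCc1cc(O)cc(OC)c1
F4 | step 9 | 4-(benzyloxy)-2-methoxy-6-pentylbenzoic trifluoroacetic anhydride | CCCCCc1cc(OCc2ccccc2)cc(OC)c1C(=O)OC(=O)C(F)(F)F
F0 | step 3 | none | none
A1 | alternative 1 | benzyl 4-[(2,4-dihydroxy-6-pentylbenzoyl)oxy]-2-methoxy-6-pentylbenzoate | CCCCCc1cc(O)cc(O)c1C(=O)Oc1cc(CCCCC)c(C(=O)OCc2ccccc2)c(OC)c1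
A2 | alternative 1 | benzyl 2-methoxy-6-pentyl-4-[(3,5,7-trioxododecanoyl)oxy]benzoate | CCCCCC(=O)CC(=O)CC(=O)CC(=O)Oc1cc(CCCCC)c(C(=O)OCc2ccccc2)c(OC)c1
A3 | alternative 1 | 4-hydroxy-6-(2-oxoheptyl)-2H-pyran-2-one | CCCCCC(=O)CC1=CC(O)=CC(=O)O1
A4 | alternative 2 | benzyl 4-hydroxy-2-methoxy-6-pentylbenzoate | CCCCCc1cc(O)cc(OC)c1C(=O)OCc1ccccc1
A5 | alternative 2 | benzyl 4-methoxy-2-oxo-6-pentyl-2H-pyran-5-carboxylate | CCCCCC1=C(C(=O)OCc2ccccc2)C(OC)=CC(=O)O1
A6 | alternative 2 | 1,1-bis(trimethylsilyloxy)ethene | C=C(O[Si](C)(C)C)O[Si](C)(C)C
A7 | alternative 3 | benzyl 4-{[4-(benzyloxy)-2-methoxy-6-pentylbenzoyl]oxy}-2-methoxy-6-pentylbenzoate | CCCCCc1cc(OC(=O)c2c(CCCCC)cc(OCc3ccccc3)cc2OC)cc(OC)c1C(=O)OCc1ccccc1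
A8 | alternative 3 | [4-(benzyloxycarbonyl)-3-methoxy-5-pentylphenyl]boronic acid | CCCCCc1cc(B(O)O)cc(OC)c1C(=O)OCc1ccccc1
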